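## Retrosynthetic overview
- Last step: O-demethylate the hindered C9 methyl ether. Before that, the ring-A 2,2-dimethylchromene forms by phenol/prenal condensation and oxa-6π-electrocyclization on an 8-hydroxy-9-methoxy-10-prenyl pterocarpan.
- The cis-fused pterocarpan forms by acid cyclization of the 2'-phenol onto the C11a benzylic cation of a 3-aryl-4-alkoxychroman. Ring closure alone fixes C11a relative to C6a.
- The chroman ring is closed by an oxa-Pictet–Spengler-type Friedel–Crafts reaction of an aryl ether onto an acetal-derived oxocarbenium ion.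
- The only free stereocenter, C6a, and the C6a–C6b bond come from an aromatic Claisen rearrangement of an aryl ether of (S)-but-3-en-2-ol-derived (R)-allylic alcohol (chirality transfer). Ozonolysis then unmasks C6 as CH2OH.
- Ring B's chromene comes from resorcinol and prenal (oxa-6π-electrocyclization) and is carried in as 7-hydroxy-2,2-dimethylchromene.

Assumptions (one line): the Claisen occurs at C6b (para to OMe, unhindered) rather than C10; the resorcinol/prenal product is mainly the separable 7-hydroxy isomer; Friedel–Crafts closure occurs at chromene C6 (para to the pyran O).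

## Route

**Step 1**
Reactants: 1 vanillin
Product: 2 3-methoxy-4-(methoxymethoxy)benzaldehyde
Conditions: MOMCl, i-Pr2NEt, CH2Cl2, 0 °C → rt
Reagents that add atoms: MOMCl, ClCOC
Why: Williamson-type O-protection of the phenol as a MOM ether, which directs lithiation later and survives the Claisen, ozonolysis and lithiation steps.

**Step 2**
Reactants: 2
Product: 3 3-methoxy-4-(methoxymethoxy)phenol
Conditions: (i) mCPBA, NaHCO3, CH2Cl2, 0 °C → rt; (ii) K2CO3, MeOH, rt
Reagents that add atoms: mCPBA, OOC(=O)c1cccc(Cl)c1
Why: Baeyer–Villiger (Dakin-type) oxidation of the electron-rich aldehyde gives the aryl formate, which methanolysis converts to the phenol that becomes O10a.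

**Step 3**
Reactants: 4 (S)-but-3-en-2-ol; 5 2-vinyl-1,3-dioxolane
Product: 6 (S,E)-4-(1,3-dioxolan-2-yl)but-3-en-2-ol
Conditions: Grubbs II (5 mol%), CH2Cl2, 40 °C (5 in 3-fold excess)
Reagents that add atoms: none
Why: Cross-metathesis gives the E-alkene, and the carbinol stereocenter from the chiral starting material is untouched.

**Step 4**
Reactants: 3; 6
Product: 7 1-{[(2R,3E)-4-(1,3-dioxolan-2-yl)but-3-en-2-yl]oxy}-3-methoxy-4-(methoxymethoxy)benzene
Conditions: PPh3, DIAD, THF, 0 °C → rt
Reagents that add atoms: none
Why: Mitsunobu etherification proceeds with SN2 inversion, so (S)-alcohol gives (R)-aryl allyl ether.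

**Step 5**
Reactants: 7
Product: 8 2-[(1S,2E)-1-(1,3-dioxolan-2-yl)but-2-en-1-yl]-5-methoxy-4-(methoxymethoxy)phenol
Conditions: PhNEt2, 200 °C, sealed tube/microwave, 2 h
Reagents that add atoms: none
Why: Aromatic Claisen [3,3] rearrangement forms the C6a–C6b bond suprafacially, and the (R)-ether with E-alkene transfers its chirality to the new benzylic stereocenter (C6a). The amine solvent keeps the acetal from reacting with the phenol.

**Step 6**
Reactants: 8
Product: 9 1-[(1S,2E)-1-(1,3-dioxolan-2-yl)but-2-en-1-yl]-4-methoxy-2,5-bis(methoxymethoxy)benzene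
Conditions: MOMCl, i-Pr2NEt, CH2Cl2, 0 °C → rt
Reagents that add atoms: MOMCl, ClCOC
Why: MOM protection of O10a makes the ring ozone-stable and stops it competing as a nucleophile later.

**Step 7**
Reactants: 9
Product: 10 (2R)-2-(1,3-dioxolan-2-yl)-2-[4-methoxy-2,5-bis(methoxymethoxy)phenyl]ethan-1-ol
Conditions: O3, CH2Cl2/MeOH, −78 °C; then NaBH4, −78 → 0 °C
Reagents that add atoms: ozone, O=[O+][O-]
Why: Ozonolysis of the only alkene, with in-situ borohydride reduction, gives the primary C6 alcohol without isolating the epimerizable α-aryl aldehyde. C6a is not touched.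

**Step 8**
Reactants: 10
Product: 11 (2R)-2-(1,3-dioxolan-2-yl)-2-[4-methoxy-2,5-bis(methoxymethoxy)-3-(3-methylbut-2-en-1-yl)phenyl]ethan-1-ol
Conditions: n-BuLi (2.5 equiv), THF, 0 °C; then CuI (10 mol%), prenyl bromide, −78 → −20 °C
Reagents that add atoms: prenyl bromide, CC(C)=CCBr
Why: Directed ortho-metalation occurs at C10, the only position flanked by two alkoxy directors (OMOM and OMe), and the aryllithium/cuprate is C-prenylated.

**Step 9**
Reactants: 12 resorcinol; 13 3-methyl-2-butenal (prenal)
Product: 14 2,2-dimethyl-2H-chromen-7-ol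
Conditions: pyridine, 120 °C, sealed tube
Reagents that add atoms: none
Why: Phenol/enal condensation to the o-quinone methide followed by oxa-6π-electrocyclization builds the dimethylchromene; the 7-hydroxy isomer is separated from the 5-hydroxy isomer.

**Step 10**
Reactants: 11; 14
Product: 15 7-{(2R)-2-(1,3-dioxolan-2-yl)-2-[4-methoxy-2,5-bis(methoxymethoxy)-3-prenylphenyl]ethoxy}-2,2-dimethyl-2H-chromene
Conditions: PPh3, DIAD, THF, 0 °C → rt
Reagents that add atoms: none
Why: Mitsunobu O-arylation of a primary alcohol with a phenol forms the C6–O5 bond. C6a is not acidic and is not touched.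

**Step 11**
Reactants: 15
Product: 16 (3R)-3-aryl-4-(2-hydroxyethoxy)chroman fused to the 2,2-dimethylpyran ring (aryl as in 15; C4 epimeric mixture)
Conditions: TMSOTf, 2,6-di-tert-butylpyridine, CH2Cl2, −78 → −30 °C; quench aq. NaHCO3/MeOH
Reagents that add atoms: none (the TMS group is lost on quench)
Why: Lewis-acid opening of the dioxolane gives an oxocarbenium ion that is trapped intramolecularly at chromene C6 (para to the pyran O) in a Friedel–Crafts/oxa-Pictet–Spengler closure. It is an isomerization of 15, the C6a stereocenter is retained, and C4 (future C11a) is left unspecified because it is erased in Step 12.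

**Step 12**
Reactants: 16
Product: 17 (6aR,11aR)-8-hydroxy-9-methoxy-10-prenylpterocarpan with the dimethylpyran fused on ring B
Conditions: TsOH·H2O, MeOH/CH2Cl2, 40 °C
Reagents that add atoms: none
Why: Acid removes both MOM groups and ionizes the benzylic C11a–OR bond to a p,o-dialkoxybenzyl cation. The freed O10a closes onto it (oxa-cyclization), and only the cis-fused 5/6 system is accessible, so C11a becomes R relative to C6a (R).

**Step 13**
Reactants: 17; 13 prenal
Product: 18 (6aR,11aR)-9-methoxy-10-prenyl-bis(2,2-dimethylpyrano)pterocarpan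
Conditions: pyridine, 130 °C, sealed tube, prenal (5 equiv)
Reagents that add atoms: none
Why: Condensation of the C8 phenol with prenal and oxa-6π-electrocyclization form the ring-A chromene at C7; C9 is blocked by OMe and C10 by prenyl, so regiochemistry is unambiguous.

**Step 14**
Reactants: 18
Product: 19 Lespecyrtin E4
Conditions: NaSEt, DMF, 100 °C
Reagents that add atoms: none
Why: SN2 thiolate demethylation cleaves the twisted, di-ortho-substituted aryl methyl ether. It avoids Lewis acids that would ionize the tertiary pyran ethers, so the stereocenters are untouched.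

## Compound list
1 | vanillin | COc1cc(C=O)ccc1O | starting material
2 | 3-methoxy-4-(methoxymethoxy)benzaldehyde | COCOc1ccc(C=O)cc1OC | intermediate
3 | 3-methoxy-4-(methoxymethoxy)phenol | COCOc1ccc(O)cc1OC | intermediate
4 | (S)-but-3-en-2-ol | C=C[C@H](C)O | starting material
5 | 2-vinyl-1,3-dioxolane | C=CC1OCCO1 | starting material
6 | (S,E)-4-(1,3-dioxolan-2-yl)but-3-en-2-ol | C[C@H](O)/C=C/C1OCCO1 | intermediate
7 | aryl (R,E)-allyl ether | C[C@@H](Oc1ccc(OCOC)c(OC)c1)/C=C/C1OCCO1 | intermediate
8 | Claisen phenol (S) | Oc1cc(OC)c(OCOC)cc1[C@H](/C=C/C)C1OCCO1 | intermediate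
9 | bis-MOM ether (S) | COCOc1cc(OC)c(OCOC)cc1[C@H](/C=C/C)C1OCCO1 | intermediate
10 | primary alcohol (R) | COCOc1cc(OC)c(OCOC)cc1[C@H](CO)C1OCCO1 | intermediate
11 | prenylated alcohol (R) | COCOc1c(CC=C(C)C)c(OC)c(OCOC)cc1[C@H](CO)C1OCCO1 | intermediate
12 | resorcinol | Oc1cccc(O)c1 | starting material
13 | 3-methyl-2-butenal (prenal) | CC(C)=CC=O | starting material
14 | 2,2-dimethyl-2H-chromen-7-ol | CC1(C)C=Cc2ccc(O)cc2O1 | intermediate
15 | aryl ether acetal (R) | COCOc1c(CC=C(C)C)c(OC)c(OCOC)cc1[C@H](COc1ccc2C=CC(C)(C)Oc2c1)C1OCCO1 | intermediate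
16 | 3-aryl-4-(2-hydroxyethoxy)chroman (C3 R; C4 unspecified) | COCOc1c(CC=C(C)C)c(OC)c(OCOC)cc1[C@@H]1COc2cc3OC(C)(C)C=Cc3cc2C1OCCO | intermediate
17 | (6aR,11aR)-8-hydroxy-9-methoxy-10-prenyl pterocarpan (ring-B pyran) | CC(C)=CCc1c(OC)c(O)cc2c1O[C@H]1c4cc5c(cc4OC[C@@H]21)OC(C)(C)C=C5 | intermediate
18 | (6aR,11aR)-9-O-methyl bis-chromene | CC(C)=CCc1c(OC)c2c(c3c1O[C@H]1c4cc5c(cc4OC[C@@H]31)OC(C)(C)C=C5)C=CC(C)(C)O2 | intermediate
19 | Lespecyrtin E4 | CC(C)=CCc1c(O)c2c(c3c1O[C@H]1c4cc5c(cc4OC[C@@H]31)OC(C)(C)C=C5)C=CC(C)(C)O2 | target

## Totals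
Total steps: 14. Longest linear sequence: 12 (1 → 2 → 3 → 7 → 8 → 9 → 10 → 11 → 15 → 16 → 17 → 18 → 19 via Steps 1, 2, 4, 5, 6, 7, 8, 10, 11, 12, 13, 14). Cross-metathesis (Step 3) and chromenol synthesis (Step 9) are parallel branches.

Three steps most likely to fail:
1. **Step 5 (aromatic Claisen).** The risks are ortho-regioselectivity (C6b versus C10) and partial erosion of ee at 200 °C. Fallback: put a removable bromine at C10 of the ring-A phenol before etherification, so only C6b can react, and convert Ar–Br to the prenyl group by Li–Br exchange and prenylation after Step 12 (replacing Step 8).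
2. **Step 11 (Friedel–Crafts closure).** The oxocarbenium can lose the C6a proton, which would epimerize C6a, or close at the wrong ring position, and the chromene is acid-sensitive. Fallback: carry C11a into the Claisen substrate as a protected benzylic carbinol that already bears the ring-B aryl, made by adding the aryllithium to an (E)-4-silyloxy-pent-2-enal from (S)-lactate. Ring B is then closed by Mitsunobu etherification instead of a C–C-forming cyclization.
3. **Step 8 (directed lithiation/prenylation with a free primary alkoxide).** O-prenylation of the alkoxide may compete with C-prenylation. Fallback: omit prenylation here, demethylate C9 at the end, and install the prenyl group by ortho C-prenylation of the C9 phenol (C10 is its only free ortho position).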